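Assumption (remark on the chemistry): the target SMILES has no stereodescriptor, so the C3'–C8'' biaryl axis is treated as configurationally undefined; acacetin and genkwanin are taken as catalogue compounds.

Numbering convention: in the genkwanin half the chromone positions are unprimed and ring B is primed (1'–6'). In the acacetin half the chromone positions are double-primed and the anisyl ring is triple-primed.

## Analysis of the target

Putraflavone (9) is 7,4'''-di-O-methylamentoflavone: two 2-aryl-5,7-dioxygenated chromen-4-ones joined by one biaryl bond, from C3' of ring B of the genkwanin-type half (5-OH, 7-OMe, 4'-OH) to C8'' of ring A of the acacetin-type half (5''-OH, 7''-OH, 4'''-OMe). There is no stereocentre. The only stereo element is the C3'–C8'' axis, which carries three ortho substituents (O4', O7'' and the C8a''–O1'' junction) and is not defined in the target.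

The feature that drives the plan is the atom string O4'–C4'–C3'–C8''–C7''–O7''. The biaryl bond is flanked by one oxygen on ring B and one on ring A of the other half, and these two oxygens are the only non-chelated free phenols of 9. The other two free phenols (5-OH and 5''-OH) are hydrogen-bonded to the C4 and C4'' carbonyl groups, and O7 and O4''' are methylated. Each half is therefore an intact natural monomer whose single reactive phenol sits beside the carbon that has to be joined.

Sensitive points:
- The pyranone rings open with hot hydroxide or alkoxide.
- Hot strong protic acid can open and reclose the acacetin pyranone through O5'' and so exchange C8'' for C6''.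
- Both methyl ethers must survive every deprotection.

The synthesis is hard for four reasons: two nearly identical, electron-poor flavones must be cross-joined; C8'' must be chosen over C6'' (both are ortho to O7''); the biaryl is hindered; and only two of six oxygens are methylated, differently in the two halves.

## Retrosynthetic reasoning

**Bridge across the axis.** Putraflavone (9) is traced back to the silicon-bridged biflavone 8, in which one di-tert-butylsilicon atom joins O4' and O7''. The two Si–O bonds are chosen because they sit on exactly the two phenols that flank the axis and must end free. The bridge therefore serves as protecting group and as tether at once. The forward reaction is a fluoride-induced cleavage of two aryl silyl ethers, which leaves methyl ethers, chelated phenols and pyranones untouched.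

**The biaryl bond (key disconnection).** In 8 the bond C3'–C8'' is part of a seven-membered ring (C7''–O–Si–O–C4'–C3'–C8''). Cutting it opens that ring and gives the acyclic bis(aryloxy)silane 7, which has iodine at C8'' and hydrogen at C3'. This is the only bond that joins the two halves, so the cut returns two complete monomers. The forward reaction is a palladium-catalysed intramolecular C–H arylation. It has four selectivity demands, each answered by the structure of 7:
- Cross- versus homo-coupling: the bridge holds exactly one molecule of each monomer.
- C–C versus C–O coupling: both phenol oxygens are occupied by silicon.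
- C8'' versus C6'': the iodine marks C8''.
- C3' versus C5': the two positions are equivalent by rotation of ring B.

**The two Si–O bonds.** Compound 7 is cut at silicon into 8-iodoacacetin (4) and genkwanin (5). The forward reaction is a stepwise silylation of the one non-chelated phenol of each monomer by a doubly electrophilic di-tert-butylsilicon reagent. The chelated 5-OH groups need no protection, and the methylation pattern of 9 is inherited from the monomers. No oxygen has to be differentiated by protecting groups on the genkwanin side at all.

**The C8''–I bond.** Compound 4 is traced back through the bis(methoxymethyl) ether 3 and its iodine-free parent 2 to acacetin (1). The detour through 2 is needed because a chelated 5-OH steers electrophiles to C6, whereas 5,7-dialkoxyflavones react at C8. The forward sequence is capping of both phenols, electrophilic iodination, and mild acid hydrolysis.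

## Alternatives that were turned down

Alternative 1: The textbook disconnection cuts C3'–C8'' intermolecularly. The forward key step is a palladium-catalysed boronate–iodide coupling of iodide 3 with the ring-B boronate A1 (the 4'-O-methoxymethyl-3'-pinacolboronate of the genkwanin half), followed by acetal hydrolysis. It was turned down for three reasons. First, A1 cannot be reached from 5: electrophiles attack the chelated ring A of 5 before ring B, so the whole genkwanin half would have to be rebuilt from a ring-B-halogenated aldehyde through chalcone formation, oxidative cyclisation and borylation. Second, the coupling joins a di-ortho-substituted iodide to an ortho-alkoxy arylboronate that is prone to protodeboronation. Third, the route is about ten steps, and each half needs its own protecting-group pattern to leave only two methyl ethers.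

Alternative 2: The purely biomimetic disconnection also cuts C3'–C8'', but with no handle on either partner. The forward key step is a one-electron oxidative phenol cross-coupling of 1 with 5 in one step. It was turned down because nothing in the substrates controls it. Homo-coupling competes with cross-coupling. Phenoxyl oxygen competes with carbon. C6'' competes with C8'', so the 3',6''-linked isomer A2 would form alongside 9 and be very hard to separate from it. Both phenols are vinylogous acids with high oxidation potentials, so over-oxidation is expected before useful conversion.

Alternative 3: The pyranone ring of the genkwanin half is cut instead (bonds C2–C3 and O1–C2). The forward key step is a base-mediated aldol condensation of the biaryl aldehyde A3 (an 8''-aryl acacetin with a formyl group where C2 will be) with the acetophenone that carries ring A, giving chalcone A4, which is then cyclised oxidatively. It was turned down because it relocates the biaryl problem without removing it: A3 still needs an intermolecular cross-coupling at C8''. In addition, the strongly basic condensation meets four free phenols and a base-sensitive pyranone, so extra protection is needed, and the oxidative cyclisation of A4 has electron-rich rings open to halogenation. The step count is at least nine.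

Key step: step 5

## Route

Step 1
Reactants: 1 acacetin (5,7-dihydroxy-2-(4-methoxyphenyl)-4H-chromen-4-one)
Product: 2 5,7-bis(methoxymethoxy)-2-(4-methoxyphenyl)-4H-chromen-4-one
Conditions: NaH (2.5 equiv), MOMCl (2.5 equiv), DMF, 0 °C → rt
Reagents that add atoms: chloromethyl methyl ether (MOMCl), COCCl
Why: Williamson-type O-alkylation of both phenoxides; NaH is needed to ionise the chelated 5-OH, and capping it removes the hydrogen bond that would otherwise direct the next step to C6.

Step 2
Reactants: 2 5,7-bis(methoxymethoxy)-2-(4-methoxyphenyl)-4H-chromen-4-one
Product: 3 8-iodo-5,7-bis(methoxymethoxy)-2-(4-methoxyphenyl)-4H-chromen-4-one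
Conditions: NIS (1.1 equiv), DMF, rt → 50 °C, dark
Reagents that add atoms: N-iodosuccinimide (NIS), O=C1CCC(=O)N1I
Why: Electrophilic aromatic iodination; in 5,7-dialkoxyflavones without a chelated 5-OH the most nucleophilic position is C8 (ortho to O7, para to O5), while C6 is flanked by two acetal groups and C3 and the anisyl ring are deactivated by the enone; acid-free conditions keep the acetals in place.

Step 3
Reactants: 3 8-iodo-5,7-bis(methoxymethoxy)-2-(4-methoxyphenyl)-4H-chromen-4-one
Product: 4 8-iodoacacetin (5,7-dihydroxy-8-iodo-2-(4-methoxyphenyl)-4H-chromen-4-one)
Conditions: 3 M HCl, MeOH–THF, 45 °C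
Reagents that add atoms: none
Why: Acid-catalysed acetal exchange with methanol removes both methoxymethyl groups (the peri one fastest, assisted by the carbonyl group); the mild temperature should avoid protodeiodination and pyranone opening, and the methyl ether is inert.

Step 4
Reactants: 4 8-iodoacacetin; 5 genkwanin (5-hydroxy-2-(4-hydroxyphenyl)-7-methoxy-4H-chromen-4-one)
Product: 7 di-tert-butyl{[5-hydroxy-8-iodo-2-(4-methoxyphenyl)-4-oxo-4H-chromen-7-yl]oxy}[4-(5-hydroxy-7-methoxy-4-oxo-4H-chromen-2-yl)phenoxy]silane, via silyl triflate 6 (not isolated)
Conditions: tBu2Si(OTf)2 (1.05 equiv), 2,6-lutidine (4 equiv), CH2Cl2–DMF, −40 → 0 °C, slow addition of 4; then 5 (1.1 equiv), DMAP (cat.), 0 → 40 °C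
Reagents that add atoms: di-tert-butylsilyl bis(trifluoromethanesulfonate), CC(C)(C)[Si](OS(=O)(=O)C(F)(F)F)(OS(=O)(=O)C(F)(F)F)C(C)(C)C
Why: Two successive O-silylations at one silicon atom; the first triflate is displaced quickly at low temperature by the only non-chelated phenol of 4 (7''-OH), the second sits on the more hindered silicon of 6 and needs the unhindered 4'-phenol of 5, DMAP and warming, which is what makes an unsymmetrical bridge possible; the chelated 5-OH groups are too hindered and too weakly nucleophilic for a di-tert-butylsilyl group.

Step 5
Reactants: 7 di-tert-butyl{[5-hydroxy-8-iodo-2-(4-methoxyphenyl)-4-oxo-4H-chromen-7-yl]oxy}[4-(5-hydroxy-7-methoxy-4-oxo-4H-chromen-2-yl)phenoxy]silane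
Product: 8 4',7''-O-(di-tert-butylsilanediyl)putraflavone (the dibenzo[d,f][1,3,2]dioxasilepine in which silicon bridges O4' and O7'' and C3' is bonded to C8'')
Conditions: Pd(OAc)2 (10 mol %), PCy3·HBF4 (20 mol %), CsO2CtBu (caesium pivalate, 3 equiv), mesitylene, 120 °C, Ar
Reagents that add atoms: none
Why: The step relies on silicon-tethered intramolecular direct arylation of a bis(aryloxy)di-tert-butylsilane, a known way to unsymmetrical 2,2'-biphenols, applied here to two flavone monomers. Zerovalent palladium, formed from Pd(OAc)2 and the phosphine, should insert into the C8''–I bond; iodide is exchanged for pivalate, and the bound pivalate removes H3' by concerted metalation–deprotonation through an eight-membered palladacycle. Reductive elimination then forms C3'–C8'' and closes the one new ring, the seven-membered dioxasilepine C7''–O–Si–O–C4'–C3'–C8''; the closure is an aryl–aryl reductive elimination at palladium, so both ring carbons are delivered by the metal. No stereocentre is formed, and the twisted axis of 8 is not a defined element of the target, so no stereocontrol is needed. Cross-selectivity and C–C over C–O coupling are secured by the bridge, which holds one molecule of each monomer and occupies both phenol oxygens. C8'' over C6'' is secured by the position of the iodine, and C3' and C5' are equivalent by rotation of ring B about its C1'–C4' axis; no other C–H bond is within reach of palladium at C8''. Ring B is electron-poor (para-chromonyl) and H3' is ortho to the silyloxy group, which is the profile that concerted metalation–deprotonation favours. Caesium pivalate is too weak a base to open the pyranones, and the tert-butyl groups shield silicon from attack by carboxylate.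

Step 6
Reactants: 8 4',7''-O-(di-tert-butylsilanediyl)putraflavone
Product: 9 putraflavone
Conditions: HF·pyridine, THF–pyridine, 0 °C → rt
Reagents that add atoms: none
Why: Fluoride-induced cleavage of both aryl–O–Si bonds of the silylene acetal (desilylation), driven by Si–F bond strength; methyl ethers, chelated phenols and pyranones are inert, so the two phenols that flank the axis are released last and nothing else changes.

## Compound list

1 | acacetin (5,7-dihydroxy-2-(4-methoxyphenyl)-4H-chromen-4-one) | COc1ccc(cc1)-c1cc(=O)c2c(O)cc(O)cc2o1 | starting material
2 | 5,7-bis(methoxymethoxy)-2-(4-methoxyphenyl)-4H-chromen-4-one | O=c1cc(-c2ccc(OC)cc2)oc2cc(OCOC)cc(OCOC)c12 | intermediate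
3 | 8-iodo-5,7-bis(methoxymethoxy)-2-(4-methoxyphenyl)-4H-chromen-4-one | O=c1cc(-c2ccc(OC)cc2)oc2c(I)c(OCOC)cc(OCOC)c12 | intermediate
4 | 8-iodoacacetin (5,7-dihydroxy-8-iodo-2-(4-methoxyphenyl)-4H-chromen-4-one) | O=c1cc(-c2ccc(OC)cc2)oc2c(I)c(O)cc(O)c12 | intermediate
5 | genkwanin (5-hydroxy-2-(4-hydroxyphenyl)-7-methoxy-4H-chromen-4-one) | O=c1cc(-c2ccc(O)cc2)oc2cc(OC)cc(O)c12 | starting material
6 | 8-iodoacacetin 7''-O-[di-tert-butyl(trifluoromethanesulfonyloxy)silyl] ether | O=c1cc(-c2ccc(OC)cc2)oc2c(I)c(O[Si](OS(=O)(=O)C(F)(F)F)(C(C)(C)C)C(C)(C)C)cc(O)c12 | intermediate
7 | di-tert-butyl{[5-hydroxy-8-iodo-2-(4-methoxyphenyl)-4-oxo-4H-chromen-7-yl]oxy}[4-(5-hydroxy-7-methoxy-4-oxo-4H-chromen-2-yl)phenoxy]silane | O=c1cc(-c2ccc(OC)cc2)oc2c(I)c(O[Si](Oc3ccc(cc3)-c3cc(=O)c4c(O)cc(OC)cc4o3)(C(C)(C)C)C(C)(C)C)cc(O)c12 | intermediate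
8 | 4',7''-O-(di-tert-butylsilanediyl)putraflavone | COc1ccc(cc1)-c1cc(=O)c2c(O)cc3O[Si](C(C)(C)C)(C(C)(C)C)Oc4ccc(cc4-c3c2o1)-c1cc(=O)c2c(O)cc(OC)cc2o1 | intermediate
9 | putraflavone | COc1ccc(-c2cc(=O)c3c(O)cc(O)c(-c4cc(-c5cc(=O)c6c(O)cc(OC)cc6o5)ccc4O)c3o2)cc1 | target

## Step count and risk

Total step count: 6. Longest linear sequence: 6 steps (1 → 2 → 3 → 4 → 7 → 8 → 9); genkwanin (5) enters unchanged at step 4.

**Step 5 (key step).** Three processes are most likely to interfere:
- Scission or scrambling of the aryl–O–Si bonds by carboxylate at 120 °C, because both phenols are acidic and therefore good leaving groups at silicon.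
- Binding of divalent palladium by the 5-hydroxy-4-oxo chelate sites.
- Hydrodeiodination before the seven-membered closure.

The fallback replaces the silicon bridge by a base-stable carbon bridge; it sets out from 4 and 5 and comes back to the route at 9. Compound 4 would be alkylated at O7'' with chloromethyl methyl sulfide (K2CO3, NaI, DMF) to give 8-iodoacacetin 7''-O-methylthiomethyl ether F1. SO2Cl2 in CH2Cl2 at 0 °C should convert the sulfide into 8-iodoacacetin 7''-O-chloromethyl ether F2. The 4'-phenoxide of 5 (K2CO3, DMF) should displace chloride to give the mixed diaryl formal F3. The same palladium-catalysed ring closure, now with K2CO3 and pivalic acid in DMA at 110 °C, which a formaldehyde acetal tolerates, should give the methylene-bridged dioxepine F4. BCl3 in CH2Cl2 (−20 → 0 °C) cleaves methylenedioxy-type acetals but not ordinary aryl methyl ethers, and after aqueous work-up should release 9.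

**Step 4.** Double substitution at silicon by two molecules of 4, stalling at the hindered mono-triflate stage, or hydrolysis of 6 by adventitious water would all lower the amount of unsymmetrical silane. The fallback builds the bridge through an isolable hydrosilane; it sets out from 4 and comes back at 7. Compound 4 would be silylated with tBu2SiHCl (imidazole, DMF) to give 8-iodoacacetin 7''-O-(di-tert-butylsilyl) ether F5, which can be purified. NBS in CH2Cl2 at 0 °C should convert Si–H into Si–Br, giving the bromosilane F6. Addition of 5 with imidazole and DMAP in DMF should then give 7.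

**Step 2.** Loss of the peri acetal group through traces of acid would restore the chelated 5-OH and turn iodination towards C6. Alternatively, conversion could be slow because no acid promoter can be used. The fallback uses acid-stable ethers so that acid-promoted iodination becomes possible; it sets out from 1 and comes back at 4. Compound 1 would be benzylated twice (BnBr, K2CO3, DMF, 80 °C) to give 5,7-di-O-benzylacacetin F7. NIS with catalytic CF3CO2H in MeCN should give 8-iodo-5,7-di-O-benzylacacetin F8. BCl3 in CH2Cl2 (−78 → −20 °C) should remove both benzyl groups without touching the methyl ether or the C–I bond and give 4.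

## Further compounds

F1 | step 5 | 8-iodoacacetin 7''-O-methylthiomethyl ether | O=c1cc(-c2ccc(OC)cc2)oc2c(I)c(OCSC)cc(O)c12
F2 | step 5 | 8-iodoacacetin 7''-O-chloromethyl ether | O=c1cc(-c2ccc(OC)cc2)oc2c(I)c(OCCl)cc(O)c12
F3 | step 5 | mixed diaryl formal of 8-iodoacacetin (O7'') and genkwanin (O4') | O=c1cc(-c2ccc(OC)cc2)oc2c(I)c(OCOc3ccc(cc3)-c3cc(=O)c4c(O)cc(OC)cc4o3)cc(O)c12
F4 | step 5 | 4',7''-O-methyleneputraflavone (methylene-bridged dibenzo[d,f][1,3]dioxepine) | COc1ccc(cc1)-c1cc(=O)c2c(O)cc3OCOc4ccc(cc4-c3c2o1)-c1cc(=O)c2c(O)cc(OC)cc2o1
F5 | step 4 | 8-iodoacacetin 7''-O-(di-tert-butylsilyl) ether | O=c1cc(-c2ccc(OC)cc2)oc2c(I)c(O[SiH](C(C)(C)C)C(C)(C)C)cc(O)c12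
F6 | step 4 | 8-iodoacacetin 7''-O-(bromodi-tert-butylsilyl) ether | O=c1cc(-c2ccc(OC)cc2)oc2c(I)c(O[Si](Br)(C(C)(C)C)C(C)(C)C)cc(O)c12
F7 | step 2 | 5,7-di-O-benzylacacetin | O=c1cc(-c2ccc(OC)cc2)oc2cc(OCc3ccccc3)cc(OCc3ccccc3)c12
F8 | step 2 | 8-iodo-5,7-di-O-benzylacacetin | O=c1cc(-c2ccc(OC)cc2)oc2c(I)c(OCc3ccccc3)cc(OCc3ccccc3)c12
A1 | alternative 1 | 5-hydroxy-7-methoxy-2-[4-(methoxymethoxy)-3-(4,4,5,5-tetramethyl-1,3,2-dioxaborolan-2-yl)phenyl]-4H-chromen-4-one | COCOc1ccc(cc1B1OC(C)(C)C(C)(C)O1)-c1cc(=O)c2c(O)cc(OC)cc2o1
A2 | alternative 2 | 3',6''-linked isomer of putraflavone | COc1ccc(cc1)-c1cc(=O)c2c(O)c(-c3cc(ccc3O)-c3cc(=O)c4c(O)cc(OC)cc4o3)c(O)cc2o1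
A3 | alternative 3 | 3-[5,7-dihydroxy-2-(4-methoxyphenyl)-4-oxo-4H-chromen-8-yl]-4-hydroxybenzaldehyde | COc1ccc(cc1)-c1cc(=O)c2c(O)cc(O)c(-c3cc(C=O)ccc3O)c2o1
A4 | alternative 3 | (E)-chalcone from A3 and the ring-A acetophenone | COc1ccc(cc1)-c1cc(=O)c2c(O)cc(O)c(-c3cc(/C=C/C(=O)c4c(O)cc(OC)cc4O)ccc3O)c2o1
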